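The closed, stirred vessel turns one G and one E into one Q, so Q stays below the smaller of the two charges.

| flask | G | E | time |
|---|---|---|---|
| amber | 0.0800 M | 0.160 M |  |
| grey | 0.0800 M | 0.320 M |  |
| teal | 0.160 M | 0.160 M |  |
| ochre | 0.240 M | 0.0800 M | 4.4 min |

| run | time / min | [Q] / M |
|---|---|---|
| amber run | 0.18 | 0.0029 |
| amber run | 0.30 | 0.0040 |
| amber run | 0.51 | 0.0076 |
| amber run | 0.88 | 0.0144 |
| amber run | 1.5 | 0.0249 |
| amber run | 2.6 | 0.0426 |
| amber run | 4.4 | 0.0624 |
| grey run | 0.18 | 0.0065 |
| grey run | 0.30 | 0.0107 |
| grey run | 0.51 | 0.0190 |
| grey run | 0.88 | 0.0333 |
| grey run | 1.5 | 0.0527 |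
| grey run | 2.6 | 0.0709 |
| grey run | 4.4 | 0.0797 |
| teal run | 0.18 | 0.0052 |
| teal run | 0.30 | 0.0102 |
| teal run | 0.51 | 0.0163 |
| teal run | 0.88 | 0.0325 |
| teal run | 1.5 | 0.0613 |
| teal run | 2.6 | 0.1010 |
| teal run | 4.4 | 0.1301 |

(scatter of a reading: 4 × 10⁻⁴ M)

- apparent order in [G] of the starting rate, round the charge of the amber run (the rate where two percent of its G have turned into Q) (one fixed amount of Q, the same in the runs compared)
- apparent order in [E] of the starting rate, round the charge of the amber run (the rate where two percent of its G have turned into Q)
- Q in the ochre run at 4.4 min, as a share of the G charged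

- Overall: G + E -> Q.
- Constant volume, constant temperature.
- Bound and free are read together.
- "The second partner" is E.
- An order is taken over about fifteen percent of the charge, up and down.

1. The ochre run holds 0.0800 M of E against 0.240 M of G. E is its limiting reagent, and its ceiling is 33.3 % of the G charged.

2. Two runs bracket ochre. Amber and grey have G as the smaller charge, equal to the E of ochre. The surplus of the other partner is 0.0800 M in amber, 0.160 M in ochre and 0.240 M in grey, so ochre stands midway.

3. At 4.4 min, the amber reading leaves 22.0 % of its G unturned, and the grey reading leaves 0.375 %, which is less than the scatter of that reading, 0.500 % of the charge.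

4. This reckoning makes two assumptions. It treats G and E as interchangeable, and it takes the logarithm of the unturned share as straight in the surplus, at fixed time and limiting charge. The unturned share of ochre is then the geometric mean of the two ends, and no rate constant enters.

5. What must be known well? The ceiling enters in full, since the share moves in proportion to it. One scatter on the amber reading shifts the share by 0.011 percentage points. One scatter down on the grey reading shifts it by 0.51 points. The grey reading is therefore the weak point, and still a small one.

6. The reckoned ochre gap is 2.87 %, the share of its E charge left unturned at the asked time. My reckoning therefore gives 32.4 % of the G charged.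

The forecast gave orders of 1 in G and 1 in E and 32 % for ochre, with the words “That points to autocatalysis”.

The flask gives orders of 1.0 in G and 1.3 in E, and 32.3 % for ochre.

    G + 2 E → Q + E (23.88 /M²/min)
    2 E ⇌ E2, settled at all times (5.120 /M)
    G + E + Q → 2 Q (95.40 /M²/min)

At 4.4 min the ochre run has a gap of 3.06 %. The conversion of G + E + Q into 2 Q keeps it that small: without that step the ochre run stands at 15.9 % at that time, a gap of 52.3 %. The teal run, with G and E charged equally, reads a wider gap than the ochre run, at 18.7 % at 4.4 min.

The runs were computed on assumed constants; the scatter is artificial.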